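**Retrosynthetic overview**

1. The plan rests on ring A: C5, C7 and C8a carry a phloroglucinol set of oxygens of which only O7 is methylated. This is the pattern of a triketide with its middle enol capped, as in the C4 methyl enol ether of 4-methoxy-6-methyl-2-pyranone; O8 and O3 lie outside this pattern and are added late.
2. Target ⇒ debenzylation; C3–OH from epoxidation of the flavone C2=C3 bond; C8–OH by para-hydroxylation directed by the free 5-OH ⇒ 5-hydroxy-7-methoxyflavone with ring B benzylated.
3. Ring C (O1–C2 bond) ⇒ oxidative cyclisation of the 2',6'-dihydroxy-4'-methoxychalcone.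
4. Ring A (C4a–C8a bond) ⇒ lactone opening and Claisen closure of a 4-methoxy-2-pyranone bearing the cinnamoylmethyl chain at C6.
5. That pyranone ⇒ C-acylation of the lithiated pyranone methyl group with the ring B cinnamoyl Weinreb amide, made from 3,5-dihydroxy-4-methoxybenzoic acid. Ring order: B (bought), A, then C.

Key step: step 6

Remark: flavone numbering (O1, C2–C4, C4a, C5–C8, C8a; ring B primed) is used for all intermediates, including the atoms that later become these positions.

**Route**

Step 1
Reactants: 1 3,5-dihydroxy-4-methoxybenzoic acid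
Product: 2 benzyl 3,5-bis(benzyloxy)-4-methoxybenzoate
Conditions: BnBr, K2CO3, DMF, 60 °C
Reagents that add atoms: benzyl bromide, BrCc1ccccc1
Why: Williamson O-alkylation of both phenoxides together with SN2 alkylation of the carboxylate should cap all three acidic sites in one operation, the 4-methoxy group being inert.

Step 2
Reactants: 2 benzyl 3,5-bis(benzyloxy)-4-methoxybenzoate
Product: 3 [3,5-bis(benzyloxy)-4-methoxyphenyl]methanol
Conditions: LiAlH4, THF, 0 °C to rt
Reagents that add atoms: none
Why: Hydride reduction of the ester should give the primary benzylic alcohol, aryl benzyl ethers being untouched by LiAlH4.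

Step 3
Reactants: 3 [3,5-bis(benzyloxy)-4-methoxyphenyl]methanol
Product: 4 3,5-bis(benzyloxy)-4-methoxybenzaldehyde
Conditions: MnO2, CH2Cl2, rt
Reagents that add atoms: none
Why: Activated MnO2 oxidises benzylic alcohols selectively to aldehydes without over-oxidation to the acid.

Step 4
Reactants: 4 3,5-bis(benzyloxy)-4-methoxybenzaldehyde
Product: 5 (2E)-3-[3,5-bis(benzyloxy)-4-methoxyphenyl]-N-methoxy-N-methylprop-2-enamide
Conditions: (EtO)2P(O)CH2C(O)N(OMe)Me, NaH, THF, 0 °C to rt
Reagents that add atoms: diethyl {2-[methoxy(methyl)amino]-2-oxoethyl}phosphonate, CCOP(=O)(CC(=O)N(C)OC)OCC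
Why: Horner–Wadsworth–Emmons olefination with a stabilised phosphonate carbanion should give the (E)-alkene and installs the acyl donor for the next step directly.

Step 5
Reactants: 6 4-methoxy-6-methyl-2H-pyran-2-one; 5 (2E)-3-[3,5-bis(benzyloxy)-4-methoxyphenyl]-N-methoxy-N-methylprop-2-enamide
Product: 8 6-{(3E)-4-[3,5-bis(benzyloxy)-4-methoxyphenyl]-2-oxobut-3-en-1-yl}-4-methoxy-2H-pyran-2-one, via 6-(lithiomethyl)-4-methoxypyran-2-one 7 (not isolated)
Conditions: LDA (1.6 equiv), 6 (1.5 equiv), THF, −78 °C; then 5, −78 to −40 °C; aq. NH4Cl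
Reagents that add atoms: none
Why: LDA deprotonates the pyranone at the C6 methyl group (lateral lithiation to a vinylogous ester enolate), and this carbanion should C-acylate on the amide carbonyl in a Weinreb ketone synthesis, the chelated tetrahedral adduct holding back the acidic diketone-like product until work-up so that neither double addition nor proton transfer consumes the anion, which is why an amide and not a cinnamate ester is the acyl donor.

Step 6
Reactants: 8 6-{(3E)-4-[3,5-bis(benzyloxy)-4-methoxyphenyl]-2-oxobut-3-en-1-yl}-4-methoxy-2H-pyran-2-one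
Product: 10 (2E)-3-[3,5-bis(benzyloxy)-4-methoxyphenyl]-1-(2,6-dihydroxy-4-methoxyphenyl)prop-2-en-1-one, via ring-opened enol-ether diketo ester 9 (not isolated)
Conditions: Mg(OMe)2 (4 equiv), MeOH, reflux; then 1 M HCl
Reagents that add atoms: none
Why: Methoxide adds to the lactone carbonyl of 8 and the ring opens reversibly, drawn forward because the freed enolate becomes part of a magnesium-chelated β-diketonate, while the former ring keeps the enol-ether double bond in the geometry that places the new methyl ester cis to the diketone chain. The central diketonate carbon (future C4a) then attacks the ester carbon (future C8a) in a Claisen, Dieckmann-type C-acylation, a 6-exo-trig closure that forms the C4a–C8a bond, expels the methoxide taken up before and, after tautomerisation of the cyclohexadienone, gives aromatic ring A with O7 still methylated. The closest known reaction type is the base-induced conversion of 6-(2-oxoalkyl)-4-oxygenated 2-pyranones into acylphloroglucinols, the laboratory counterpart of chalcone-type polyketide folding. No stereocentre is formed and the (E)-alkene is not involved. The step needs C-acylation at C4a to win over the aldol mode (the vinylogous ester carbon attacking the side-chain ketone, which would lead to a resorcylate) and over closure through oxygen; the divalent magnesium ion secures this by holding the diketone as a planar chelate whose central carbon is the strongest carbon nucleophile and by activating the ester through coordination, whereas free alkali enolates lean towards the aldol path. The two phenols of 10 are equivalent, so the later closure of ring C has no regiochemical choice.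

Step 7
Reactants: 10 (2E)-3-[3,5-bis(benzyloxy)-4-methoxyphenyl]-1-(2,6-dihydroxy-4-methoxyphenyl)prop-2-en-1-one
Product: 12 2-[3,5-bis(benzyloxy)-4-methoxyphenyl]-5-hydroxy-7-methoxy-4H-chromen-4-one, via flavanone 11 (not isolated)
Conditions: I2 (10 mol %), DMSO, 130 °C
Reagents that add atoms: none
Why: Iodine-catalysed oxidative cyclisation of a 2'-hydroxychalcone (oxa-Michael closure of O1 onto C2, α-iodination at C3 and loss of HI, with DMSO reoxidising iodide) should give the flavone, and any flavanone already formed during step 6 converges to the same product.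

Step 8
Reactants: 12 2-[3,5-bis(benzyloxy)-4-methoxyphenyl]-5-hydroxy-7-methoxy-4H-chromen-4-one
Product: 14 2-[3,5-bis(benzyloxy)-4-methoxyphenyl]-5,8-dihydroxy-7-methoxy-4H-chromen-4-one, via C8 aryl sulfate potassium salt 13 (not isolated)
Conditions: K2S2O8, KOH, H2O/pyridine, 15 °C; then HCl, Na2SO3, H2O, 80 °C
Reagents that add atoms: potassium peroxodisulfate, [K+].[K+].[O-]S(=O)(=O)OOS(=O)(=O)[O-]
Why: Elbs persulfate oxidation, in which the only free phenoxide (O5) directs attack of peroxodisulfate to its para carbon C8 to give the aryl sulfate that mild acid hydrolyses to the quinol, is the classical way to turn 5-hydroxyflavones into 5,8-dihydroxyflavones, and every other oxygen is capped as an ether.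

Step 9
Reactants: 14 2-[3,5-bis(benzyloxy)-4-methoxyphenyl]-5,8-dihydroxy-7-methoxy-4H-chromen-4-one
Product: 15 5,8-bis(benzyloxy)-2-[3,5-bis(benzyloxy)-4-methoxyphenyl]-7-methoxy-4H-chromen-4-one
Conditions: BnBr, K2CO3, KI (cat.), DMF, 70 °C, N2
Reagents that add atoms: benzyl bromide, BrCc1ccccc1
Why: Williamson etherification with heating should cap the free 8-OH and the chelated 5-OH, the inert atmosphere keeping the quinol from air oxidation, so that no free phenol meets the dioxirane in the next step.

Step 10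
Reactants: 15 5,8-bis(benzyloxy)-2-[3,5-bis(benzyloxy)-4-methoxyphenyl]-7-methoxy-4H-chromen-4-one
Product: 17 5,8-bis(benzyloxy)-2-[3,5-bis(benzyloxy)-4-methoxyphenyl]-3-hydroxy-7-methoxy-4H-chromen-4-one, via 2,3-epoxide 16 (not isolated)
Conditions: DMDO, acetone/CH2Cl2, 0 °C to rt; then p-TsOH (cat.), CH2Cl2, rt
Reagents that add atoms: dimethyldioxirane, CC1(C)OO1
Why: Dioxirane epoxidation of the C2=C3 bond of a fully O-alkylated flavone followed by acid-catalysed opening of the epoxide at C2 (oxocarbenium ion stabilised by O1) and loss of the C3 proton is the established flavone-to-flavonol conversion.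

Step 11
Reactants: 17 5,8-bis(benzyloxy)-2-[3,5-bis(benzyloxy)-4-methoxyphenyl]-3-hydroxy-7-methoxy-4H-chromen-4-one
Product: 18 2-(3,5-dihydroxy-4-methoxyphenyl)-3,5,8-trihydroxy-7-methoxy-4H-chromen-4-one
Conditions: H2 (1 atm), Pd/C, THF/MeOH, rt; work-up under N2
Reagents that add atoms: none
Why: Catalytic hydrogenolysis should cleave the four aryl benzyl ethers while the two methyl ethers and the flavonol chromophore persist, and the air-sensitive 5,8-quinol is handled under inert gas.

**Compound list**

1 | 3,5-dihydroxy-4-methoxybenzoic acid | COc1c(O)cc(C(=O)O)cc1O | starting material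
2 | benzyl 3,5-bis(benzyloxy)-4-methoxybenzoate | COc1c(OCc2ccccc2)cc(C(=O)OCc2ccccc2)cc1OCc1ccccc1 | intermediate
3 | [3,5-bis(benzyloxy)-4-methoxyphenyl]methanol | COc1c(OCc2ccccc2)cc(CO)cc1OCc1ccccc1 | intermediate
4 | 3,5-bis(benzyloxy)-4-methoxybenzaldehyde | COc1c(OCc2ccccc2)cc(C=O)cc1OCc1ccccc1 | intermediate
5 | (2E)-3-[3,5-bis(benzyloxy)-4-methoxyphenyl]-N-methoxy-N-methylprop-2-enamide | CON(C)C(=O)/C=C/c1cc(OCc2ccccc2)c(OC)c(OCc2ccccc2)c1 | intermediate
6 | 4-methoxy-6-methyl-2H-pyran-2-one | COc1cc(C)oc(=O)c1 | starting material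
7 | 6-(lithiomethyl)-4-methoxy-2H-pyran-2-one | COc1cc(C[Li])oc(=O)c1 | intermediate (not isolated)
8 | 6-{(3E)-4-[3,5-bis(benzyloxy)-4-methoxyphenyl]-2-oxobut-3-en-1-yl}-4-methoxy-2H-pyran-2-one | COc1cc(CC(=O)/C=C/c2cc(OCc3ccccc3)c(OC)c(OCc3ccccc3)c2)oc(=O)c1 | intermediate
9 | methyl (2E,8E)-9-[3,5-bis(benzyloxy)-4-methoxyphenyl]-3-methoxy-5,7-dioxonona-2,8-dienoate, present as its magnesium diketonate | COC(=O)/C=C(OC)\CC(=O)CC(=O)/C=C/c1cc(OCc2ccccc2)c(OC)c(OCc2ccccc2)c1 | intermediate (not isolated)
10 | (2E)-3-[3,5-bis(benzyloxy)-4-methoxyphenyl]-1-(2,6-dihydroxy-4-methoxyphenyl)prop-2-en-1-one | COc1cc(O)c(C(=O)/C=C/c2cc(OCc3ccccc3)c(OC)c(OCc3ccccc3)c2)c(O)c1 | intermediate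
11 | 2-[3,5-bis(benzyloxy)-4-methoxyphenyl]-5-hydroxy-7-methoxychroman-4-one, racemic at C2, the centre being erased in the same step | COc1cc(O)c2C(=O)CC(c3cc(OCc4ccccc4)c(OC)c(OCc4ccccc4)c3)Oc2c1 | intermediate (not isolated)
12 | 2-[3,5-bis(benzyloxy)-4-methoxyphenyl]-5-hydroxy-7-methoxy-4H-chromen-4-one | COc1cc(O)c2c(=O)cc(-c3cc(OCc4ccccc4)c(OC)c(OCc4ccccc4)c3)oc2c1 | intermediate
13 | potassium 2-[3,5-bis(benzyloxy)-4-methoxyphenyl]-5-hydroxy-7-methoxy-4-oxo-4H-chromen-8-yl sulfate | COc1cc(O)c2c(=O)cc(-c3cc(OCc4ccccc4)c(OC)c(OCc4ccccc4)c3)oc2c1OS(=O)(=O)[O-].[K+] | intermediate (not isolated)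
14 | 2-[3,5-bis(benzyloxy)-4-methoxyphenyl]-5,8-dihydroxy-7-methoxy-4H-chromen-4-one | COc1cc(O)c2c(=O)cc(-c3cc(OCc4ccccc4)c(OC)c(OCc4ccccc4)c3)oc2c1O | intermediate
15 | 5,8-bis(benzyloxy)-2-[3,5-bis(benzyloxy)-4-methoxyphenyl]-7-methoxy-4H-chromen-4-one | COc1cc(OCc2ccccc2)c2c(=O)cc(-c3cc(OCc4ccccc4)c(OC)c(OCc4ccccc4)c3)oc2c1OCc1ccccc1 | intermediate
16 | 2,3-epoxide of 15 (oxirane across C2–C3, necessarily cis-fused, racemic; both centres are erased on opening) | COc1cc(OCc2ccccc2)c2C(=O)C3OC3(c3cc(OCc4ccccc4)c(OC)c(OCc4ccccc4)c3)Oc2c1OCc1ccccc1 | intermediate (not isolated)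
17 | 5,8-bis(benzyloxy)-2-[3,5-bis(benzyloxy)-4-methoxyphenyl]-3-hydroxy-7-methoxy-4H-chromen-4-one | COc1cc(OCc2ccccc2)c2c(=O)c(O)c(-c3cc(OCc4ccccc4)c(OC)c(OCc4ccccc4)c3)oc2c1OCc1ccccc1 | intermediate
18 | 2-(3,5-dihydroxy-4-methoxyphenyl)-3,5,8-trihydroxy-7-methoxy-4H-chromen-4-one (no stereocentre) | COc1cc(O)c2c(=O)c(O)c(-c3cc(O)c(OC)c(O)c3)oc2c1O | target

**Step count**

Total: 11 steps. Longest linear sequence: 11 steps (1 to 18); pyranone 6 enters as a purchased partner in step 5.

**Steps most likely to fail, with fallbacks**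

Step 8 (Elbs oxidation). The chelated, sparingly soluble phenoxide may react only to low conversion. The quinol formed may be oxidised further in the alkaline medium, and the hot acid used for sulfate hydrolysis may loosen a benzyl ether. The fallback replaces persulfate chemistry by electrophilic halogenation and metal-catalysed C–B and C–O bond formation. It sets out from 12 and comes back at 15.
- Benzylation of the 5-OH (BnBr, K2CO3, DMF, 70 °C) should give 5-(benzyloxy)-2-[3,5-bis(benzyloxy)-4-methoxyphenyl]-7-methoxy-4H-chromen-4-one F1.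
- Iodination with N-iodosuccinimide and catalytic CF3CO2H in MeCN should then go to C8, the position attacked in 5,7-dialkoxyflavones, giving 5-(benzyloxy)-2-[3,5-bis(benzyloxy)-4-methoxyphenyl]-8-iodo-7-methoxy-4H-chromen-4-one F2.
- Miyaura borylation (bis(pinacolato)diboron, Pd(dppf)Cl2, KOAc, dioxane, 90 °C) should give the 8-(4,4,5,5-tetramethyl-1,3,2-dioxaborolan-2-yl) derivative of F1, F3.
- Oxidation with NaBO3 in THF/H2O should give 5-(benzyloxy)-2-[3,5-bis(benzyloxy)-4-methoxyphenyl]-8-hydroxy-7-methoxy-4H-chromen-4-one F4.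
- Benzylation of the 8-OH (BnBr, K2CO3, DMF) then gives 15.

Step 6 (pyranone unfolding and Claisen folding). The ring-opened intermediate may close through the aldol manifold or through oxygen. Methoxide may also cleave the diketone by retro-Claisen fragmentation or add to the enone. The fallback builds the same chalcone by a Claisen–Schmidt condensation on a preformed ring A. It sets out from aldehyde 4 and comes back at 10.
- Commercial 1-(2,6-dihydroxy-4-methoxyphenyl)ethanone F5 is converted with chloromethyl methyl ether and NaH in DMF into 1-[4-methoxy-2,6-bis(methoxymethoxy)phenyl]ethanone F6.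
- Condensation of F6 with 4 (KOH, EtOH, rt) should give (2E)-3-[3,5-bis(benzyloxy)-4-methoxyphenyl]-1-[4-methoxy-2,6-bis(methoxymethoxy)phenyl]prop-2-en-1-one F7.
- Removal of both acetals (HCl, MeOH, 50 °C) gives 10; any flavanone formed at this point is taken on through step 7 as before.

Step 5 (acylation of the lithiated pyranone). The delocalised carbanion may add to the β-carbon of the cinnamoyl amide instead of its carbonyl, or the tetrahedral adduct may revert to the stabilised carbanion before work-up. The fallback exchanges acylation for aldol addition and oxidation. It sets out from 5 and comes back at 8.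
- Reduction of 5 with DIBAL-H (THF, −78 °C) should give (2E)-3-[3,5-bis(benzyloxy)-4-methoxyphenyl]prop-2-enal F8.
- Carbanion 7, generated as in step 5, should add to the aldehyde carbonyl of F8 in a 1,2-aldol fashion to give racemic 6-{(3E)-4-[3,5-bis(benzyloxy)-4-methoxyphenyl]-2-hydroxybut-3-en-1-yl}-4-methoxy-2H-pyran-2-one F9.
- Oxidation of the allylic alcohol with MnO2 in CH2Cl2 (or Dess–Martin periodinane) gives 8.

**Further compounds**

F1 | step 8 | 5-(benzyloxy)-2-[3,5-bis(benzyloxy)-4-methoxyphenyl]-7-methoxy-4H-chromen-4-one | COc1cc(OCc2ccccc2)c2c(=O)cc(-c3cc(OCc4ccccc4)c(OC)c(OCc4ccccc4)c3)oc2c1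
F2 | step 8 | 5-(benzyloxy)-2-[3,5-bis(benzyloxy)-4-methoxyphenyl]-8-iodo-7-methoxy-4H-chromen-4-one | COc1cc(OCc2ccccc2)c2c(=O)cc(-c3cc(OCc4ccccc4)c(OC)c(OCc4ccccc4)c3)oc2c1I
F3 | step 8 | 5-(benzyloxy)-2-[3,5-bis(benzyloxy)-4-methoxyphenyl]-7-methoxy-8-(4,4,5,5-tetramethyl-1,3,2-dioxaborolan-2-yl)-4H-chromen-4-one | COc1cc(OCc2ccccc2)c2c(=O)cc(-c3cc(OCc4ccccc4)c(OC)c(OCc4ccccc4)c3)oc2c1B1OC(C)(C)C(C)(C)O1
F4 | step 8 | 5-(benzyloxy)-2-[3,5-bis(benzyloxy)-4-methoxyphenyl]-8-hydroxy-7-methoxy-4H-chromen-4-one | COc1cc(OCc2ccccc2)c2c(=O)cc(-c3cc(OCc4ccccc4)c(OC)c(OCc4ccccc4)c3)oc2c1O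
F5 | step 6 | 1-(2,6-dihydroxy-4-methoxyphenyl)ethanone | CC(=O)c1c(O)cc(OC)cc1O
F6 | step 6 | 1-[4-methoxy-2,6-bis(methoxymethoxy)phenyl]ethanone | CC(=O)c1c(OCOC)cc(OC)cc1OCOC
F7 | step 6 | (2E)-3-[3,5-bis(benzyloxy)-4-methoxyphenyl]-1-[4-methoxy-2,6-bis(methoxymethoxy)phenyl]prop-2-en-1-one | COCOc1cc(OC)cc(OCOC)c1C(=O)/C=C/c1cc(OCc2ccccc2)c(OC)c(OCc2ccccc2)c1
F8 | step 5 | (2E)-3-[3,5-bis(benzyloxy)-4-methoxyphenyl]prop-2-enal | O=C/C=C/c1cc(OCc2ccccc2)c(OC)c(OCc2ccccc2)c1
F9 | step 5 | 6-{(3E)-4-[3,5-bis(benzyloxy)-4-methoxyphenyl]-2-hydroxybut-3-en-1-yl}-4-methoxy-2H-pyran-2-one (racemic) | COc1cc(CC(O)/C=C/c2cc(OCc3ccccc3)c(OC)c(OCc3ccccc3)c2)oc(=O)c1
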